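## Structural features

The target is a linear chain of seven benzene rings (A to G) held together only by six diaryl ether oxygens; it carries eighteen free phenolic hydroxyls and has no stereocentre. Rings A, B, D and F are 1,2,3,5-tetraoxygenated, rings C and E are pentaoxygenated with one ring hydrogen each, and ring G is a 3,4,5-trihydroxyphenyl group. With C1 of each of rings B to G taken as the carbon whose ether oxygen leads back towards ring A, each ether oxygen sits on one side on a carbon flanked by two oxygenated carbons (A C1, B C4, C C6, D C4, E C6, F C4) and on the other side on a less crowded carbon (B C1, C C1, D C1, E C1, F C1, G C1). The free polyphenol is easily oxidised in air or base, and its rings, above all the phloroglucinol-type ring A, are strongly nucleophilic towards electrophiles such as formaldehyde equivalents, so the hydroxyls must stay masked until the last step. The real difficulty is twofold: six hindered ether bonds between electron-rich rings, and two pentaoxygenated rings whose single hydrogen must be in the right place. The key step uses the fact that C3, C4, C5 and C6 of ring C are four contiguous oxygen-bearing carbons, which map onto the four carbons of a squarate, while C1 and C2 map onto a 2-aryloxyvinyl unit whose oxygen is already the ether to ring B. Ring E shows the same pattern relative to ring D, so the same construction can be used twice.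

## Logic of the disconnections

41 to 40 to 39: the sixteen O–benzyl bonds and the two O–CH2OMe bonds are cut. The free polyphenol is too sensitive to carry, benzyl ethers fall under neutral hydrogenolysis, and the two acetals are removed one step earlier so that no formaldehyde equivalent meets the unprotected rings. The forward demand is a clean sixteen-fold hydrogenolysis with exclusion of air.

39 to 38 + 18: the bond between the ring E C6 oxygen and ring F C1 is cut. The oxygen stays on the crowded carbon as a phenol and the partner carries boron on its unhindered carbon, so rings F and G arrive together. The forward step must arylate a phenol with two ortho substituents under oxidative copper mediation.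

38 to 35, and 35 to 32 + 24: the ring E C6–C1 bond is cut, then the bond from the cyclobutenone quaternary carbon to the vinyl group and the acetal cap. This is the same ring expansion as the key step, applied a second time, and it removes a whole pentaoxygenated ring. The forward steps need a bromine–lithium exchange in the presence of ten ether groups and one acetal.

32 to 31 + 9: the bond between the ring C C6 oxygen and ring D C1 is cut. Because 9 already carries the Z bromovinyl ether on its hindered oxygen, ring D arrives ready for the next ring expansion with no separate deprotection and vinylation. The vinyl bromide must survive Cu(OAc)2 and amine base at room temperature.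

31 to 28 (key step): the ring C bond C6–C1 is cut, which unfolds the arene into a cyclobutenone bearing a Z aryloxyvinyl group. All five oxygens of ring C are then in place with only the C6 oxygen unmasked. The forward step needs outward rotation of the oxygen donor on the sp3 carbon during ring opening. A vinyl rather than an alkynyl group is used because donor-substituted alkynyl analogues are known to divert to five-membered ring closure.

28 to 25 + 24: the bond from the quaternary carbon to the vinyl carbon and the O–CH2OMe bond are cut. The four oxygenated carbons come from symmetric 24, so there is no regiochemical question in the addition. The Z geometry is required because lithium and aryloxy are then cis and cannot undergo anti elimination.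

25 to 22 + 9: the bond between the ring A C1 oxygen and ring B C1 is cut, by the same coupling as used later for ring D. This makes 9 a monomer that is used twice and shortens the way to 28.

9 to 8, 8 to 6 + 7, 6 to 5, 5 to 3, 3 to 1 + 2: the boronic acid is traced to its pinacol ester, the bromovinyl ether to the phenol and a two-carbon unit, the C–B bond to a C–Br bond, the phenol to an aldehyde, and the two benzyl ethers to two fluorides activated by that aldehyde and displaced by two molecules of 2. The boron must be put in before the vinyl bromide, because no metalation would distinguish aryl from vinyl bromide afterwards.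

18 to 15, 15 to 5 + 14, 14 to 11, 11 to 5 + 10: the F–G boronic acid comes from the bromide, whose F C4–O–G bond is made from 5 and 14; 14 itself is 5 benzylated and borylated. One intermediate, 5, thus feeds rings B, D, F and G.

22 to 20, 20 to 19 + 10, and 24 to 23 + 2: the ring A phenol comes from an aldehyde by oxygen insertion, and that aldehyde from commercial 19 and three molecules of 10; the formyl group of 19 suppresses C-benzylation. 24 comes from 23 and two molecules of 2 by loss of water.

## Other disconnections considered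

Alternative 1: The three ether bonds B–O–C(C1), D–O–E(C1) and F–O–G(C1) are traced back to aryl ester links in the permethylated tris-ester A1. Ni(cod)2 (zerovalent nickel) with 3,4-bis(dicyclohexylphosphino)thiophene would insert into each C(acyl)–O bond, lose CO and reductively eliminate to give the octadecamethyl ether A2.
- In favour: esters of hindered phenols are far easier to form than hindered diaryl ethers, the acyl parts of rings C, E and G are gallic-acid-like, and three ether bonds would arise in one operation. On convergence and on steps spent per ether bond this is better than the chosen plan.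
- Against: this decarbonylation is best established for electron-poor acyl groups and unhindered phenoxides. In A1 the acyl rings are electron-rich, two of them carry an ortho aryloxy group, and each phenoxide has two ortho methoxy groups. Three consecutive events must all succeed in one molecule, and partial reaction would give mixtures that are hard to separate.
- Comparison: the pentaoxygenated rings C and E would still have to be made separately, as the aryloxy-substituted acyl halves of A1, so the alternative does not address what the squarate ring expansion solves. The endgame from A2 needs eighteen O-demethylations with a strong Lewis acid, which is harsher than hydrogenolysis.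

Alternative 2: Both ether bonds of ring F are cut. The complex A3, [CpRu(η6-2,5-dichloro-1,3-bis(benzyloxy)benzene)]PF6 (divalent ruthenium), would react first with the phenoxide of the perbenzylated A–E pentamer phenol A4 at the unflanked chloride and then with the phenoxide of 3,4,5-tris(benzyloxy)phenol A5 at the flanked chloride, giving the ruthenium complex A6.
- In favour: π-complexation should make even the chloride between two benzyloxy groups open to nucleophilic aromatic substitution under mild conditions. No oxidant is present, which suits electron-rich phenols and is better on that point than the oxidative copper coupling of step 19. Two bonds form in one pot.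
- Against: ruthenium is stoichiometric and A3 must first be prepared by arene complexation. Site selectivity of the first substitution rests on sterics only. The second substitution takes place on a complex made much less electrophilic by three donor oxygens. The metal must finally be released by photolysis, with a risk of migration to another of the electron-rich rings.
- Comparison: A4 must still be made, including rings C and E, so this complements the ring expansion and does not replace it. In step count for rings F and G it is about equal to the chosen plan (complexation, one-pot substitution and decomplexation against steps 8, 9 and 19).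

Alternative 3: The ring A bond C1–C2 is cut. LiN(i-Pr)2 would close the methyl 6-aryloxy-3,5-dioxohexanoate A7 of the benzylated B–G hexamer by Claisen attack of C6 on the ester carbon, giving the heptamer A8 with a free phloroglucinol ring A.
- In favour: ring A would arrive with three fewer benzyl groups. The A–O–B link would be made by alkylating an unhindered ring B phenol instead of arylating a crowded one, which is better on that bond than step 13. Like the chosen key step, it builds an oxygenated arene from a non-aromatic precursor with regiochemistry fixed by connectivity, so on that point the two are equal.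
- Against: C6 is the least acidic carbon of the chain, so a polyanion is needed. O-acylation by the C5 enolate (lactonisation) and aldol closures compete. A free phloroglucinol ring would be generated under strong base in a molecule with fifteen benzyl ethers and carried through the endgame.
- Comparison: the chain would have to be built at a late stage on a hexamer whose ring B oxygen needs its own protecting group. The chosen plan makes ring A in two steps from 19 and attaches it in one, so nothing is gained in step count, and the difficult rings C and E are not touched.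

Key step: step 15

Assumption: ring C of 28 and of 31 was mapped atom by atom onto the target and both structures are consistent with it. The Z bromovinyl ether is built into monomer 9, and ring A is taken from 19 because direct O-benzylation of phloroglucinol is compromised by C-benzylation.

Assumption: 7 is the commercial mixture of E and Z isomers; both converge on bromoethyne, which is generated and consumed only in solution under argon.

Abbreviations: Bn = benzyl, MOM = methoxymethyl, pin = pinacolato. "A–B aryl" is 2,6-bis(benzyloxy)-4-[2,4,6-tris(benzyloxy)phenoxy]phenyl. "A–D aryl" is the aryl group of 32 that is bound to the vinyl ether oxygen (ring D C4 with rings A to C attached).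

## Route

Step 1
Reactants: 1 4-bromo-2,6-difluorobenzaldehyde; 2 benzyl alcohol
Product: 3 2,6-bis(benzyloxy)-4-bromobenzaldehyde
Conditions: BnOH (2.5 equiv), Cs2CO3 (3 equiv), DMF, 70 °C
Reagents that add atoms: benzyl alcohol (second equivalent), OCc1ccccc1
Why: Double nucleophilic aromatic substitution, one molecule of benzyl alcohol per fluoride; both fluorides are ortho to the formyl group, which stabilises the Meisenheimer intermediates, while bromide is a much poorer leaving group in this mechanism and should stay.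

Step 2
Reactants: 3 2,6-bis(benzyloxy)-4-bromobenzaldehyde
Product: 5 2,6-bis(benzyloxy)-4-bromophenol, via aryl formate 4 (not isolated)
Conditions: mCPBA, NaHCO3, CH2Cl2, 0 °C to rt; then K2CO3, MeOH, rt
Reagents that add atoms: mCPBA, OOC(=O)c1cccc(Cl)c1
Why: Baeyer–Villiger oxidation of an electron-rich benzaldehyde, in which the aryl group migrates in preference to hydride; mild methanolysis of the formate frees the phenol without touching the benzyl ethers or the bromide.

Step 3
Reactants: 5 2,6-bis(benzyloxy)-4-bromophenol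
Product: 6 2,6-bis(benzyloxy)-4-(4,4,5,5-tetramethyl-1,3,2-dioxaborolan-2-yl)phenol
Conditions: B2pin2, PdCl2(dppf) (3 mol %), KOAc, 1,4-dioxane, 90 °C
Reagents that add atoms: bis(pinacolato)diboron, CC1(C)OB(OC1(C)C)B1OC(C)(C)C(C)(C)O1
Why: Miyaura borylation; free phenols are tolerated with the weak base KOAc, and the aryl bromide is the only site for oxidative addition.

Step 4
Reactants: 6 2,6-bis(benzyloxy)-4-(4,4,5,5-tetramethyl-1,3,2-dioxaborolan-2-yl)phenol; 7 1,2-dibromoethene (E/Z mixture)
Product: 8 2-(3,5-bis(benzyloxy)-4-{[(Z)-2-bromoethenyl]oxy}phenyl)-4,4,5,5-tetramethyl-1,3,2-dioxaborolane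
Conditions: 7 (3 equiv), Cs2CO3, DMF, 70 °C, Ar
Reagents that add atoms: none
Why: Elimination–addition: base converts 7 into bromoethyne, and the phenoxide adds anti to its unsubstituted carbon so that oxygen and bromine end up cis (Z); a pinacol boronate should tolerate carbonate in dry DMF as it does in routine O-alkylations of hydroxyphenyl boronates.

Step 5
Reactants: 8 2-(3,5-bis(benzyloxy)-4-{[(Z)-2-bromoethenyl]oxy}phenyl)-4,4,5,5-tetramethyl-1,3,2-dioxaborolane
Product: 9 (3,5-bis(benzyloxy)-4-{[(Z)-2-bromoethenyl]oxy}phenyl)boronic acid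
Conditions: NaIO4, NH4OAc, acetone/H2O, rt
Reagents that add atoms: water, O
Why: Oxidative cleavage of the pinacol ester; periodate destroys the liberated diol and so drives the hydrolysis, and the near-neutral medium should leave the vinyl ether and benzyl ethers intact.

Step 6
Reactants: 5 2,6-bis(benzyloxy)-4-bromophenol; 10 benzyl bromide
Product: 11 1,2,3-tris(benzyloxy)-5-bromobenzene
Conditions: BnBr, K2CO3, DMF, 50 °C
Reagents that add atoms: none
Why: Williamson etherification of a phenoxide with a reactive benzylic halide.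

Step 7
Reactants: 11 1,2,3-tris(benzyloxy)-5-bromobenzene
Product: 14 [3,4,5-tris(benzyloxy)phenyl]boronic acid, via aryllithium 12 (not isolated), via lithium borate 13 (not isolated)
Conditions: n-BuLi, THF, −78 °C; B(Oi-Pr)3, −78 °C to rt; 1 M HCl
Reagents that add atoms: triisopropyl borate, CC(C)OB(OC(C)C)OC(C)C; water, O
Why: Bromine–lithium exchange is much faster at −78 °C than benzylic deprotonation; the aryllithium is trapped by the borate and the ate complex is hydrolysed to the boronic acid.

Step 8
Reactants: 5 2,6-bis(benzyloxy)-4-bromophenol; 14 [3,4,5-tris(benzyloxy)phenyl]boronic acid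
Product: 15 1,3-bis(benzyloxy)-5-bromo-2-[3,4,5-tris(benzyloxy)phenoxy]benzene
Conditions: Cu(OAc)2 (1 equiv), pyridine, 4 Å MS, CH2Cl2, dry air, rt
Reagents that add atoms: none
Why: Chan–Lam coupling: the unhindered aryl group passes from boron to divalent copper, and C–O reductive elimination from a trivalent copper aryl phenoxide forms the ether at room temperature, with air returning copper to the divalent state; the aryl bromide is inert and the ortho and para positions of the phenol are blocked against oxidative C–C coupling.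

Step 9
Reactants: 15 1,3-bis(benzyloxy)-5-bromo-2-[3,4,5-tris(benzyloxy)phenoxy]benzene
Product: 18 {3,5-bis(benzyloxy)-4-[3,4,5-tris(benzyloxy)phenoxy]phenyl}boronic acid, via aryllithium 16 (not isolated), via lithium borate 17 (not isolated)
Conditions: n-BuLi, THF, −78 °C; B(Oi-Pr)3, −78 °C to rt; 1 M HCl
Reagents that add atoms: triisopropyl borate, CC(C)OB(OC(C)C)OC(C)C; water, O
Why: Same lithiation–borylation as step 7; the diaryl ether and benzyl ethers are inert to n-BuLi during the short exchange at −78 °C.

Step 10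
Reactants: 19 2,4,6-trihydroxybenzaldehyde; 10 benzyl bromide
Product: 20 2,4,6-tris(benzyloxy)benzaldehyde
Conditions: BnBr (3.6 equiv), K2CO3, DMF, 60 °C
Reagents that add atoms: benzyl bromide (second equivalent), BrCc1ccccc1; benzyl bromide (third equivalent), BrCc1ccccc1
Why: Threefold Williamson etherification, one molecule of benzyl bromide per hydroxyl; the formyl group lowers the ring nucleophilicity, so O-alkylation should prevail over the C-benzylation that affects phloroglucinol itself.

Step 11
Reactants: 20 2,4,6-tris(benzyloxy)benzaldehyde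
Product: 22 2,4,6-tris(benzyloxy)phenol, via aryl formate 21 (not isolated)
Conditions: mCPBA, NaHCO3, CH2Cl2, 0 °C to rt; then K2CO3, MeOH, rt
Reagents that add atoms: mCPBA, OOC(=O)c1cccc(Cl)c1
Why: Baeyer–Villiger oxidation with migration of the very electron-rich aryl group; the formate protects the product phenol from over-oxidation until it is cleaved by methanolysis.

Step 12
Reactants: 23 squaric acid; 2 benzyl alcohol
Product: 24 dibenzyl squarate (3,4-bis(benzyloxy)cyclobut-3-ene-1,2-dione)
Conditions: BnOH (2.5 equiv), PhMe, reflux, Dean–Stark trap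
Reagents that add atoms: benzyl alcohol (second equivalent), OCc1ccccc1
Why: Twofold esterification of a vinylogous acid with azeotropic removal of water; squaric acid is acidic enough to catalyse its own esterification, as in the standard preparation of dialkyl squarates.

Step 13
Reactants: 22 2,4,6-tris(benzyloxy)phenol; 9 (3,5-bis(benzyloxy)-4-{[(Z)-2-bromoethenyl]oxy}phenyl)boronic acid
Product: 25 1,3-bis(benzyloxy)-2-{[(Z)-2-bromoethenyl]oxy}-5-[2,4,6-tris(benzyloxy)phenoxy]benzene (A–B bromovinyl ether)
Conditions: Cu(OAc)2 (1 equiv), pyridine, 4 Å MS, CH2Cl2, dry air, rt; 9 (1.5 equiv)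
Reagents that add atoms: none
Why: Chan–Lam coupling as in step 8; the boron-bearing carbon of 9 is flanked by hydrogens, the phenol is blocked at both ortho positions and para, and a vinyl bromide does not react with divalent copper and pyridine at room temperature.

Step 14
Reactants: 25 A–B bromovinyl ether; 24 dibenzyl squarate
Product: 28 racemic 2,3-bis(benzyloxy)-4-(methoxymethoxy)-4-[(Z)-2-(A–B aryloxy)ethenyl]cyclobut-2-en-1-one, via vinyllithium 26 (not isolated), via lithium alkoxide 27 (not isolated)
Conditions: t-BuLi (2.0 equiv), THF, −78 °C; 24, −78 °C; MOMCl, −78 to 0 °C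
Reagents that add atoms: chloromethyl methyl ether, COCCl
Why: Bromine–lithium exchange proceeds with retention, and the Z vinyllithium has lithium and aryloxy cis so it cannot eliminate anti at −78 °C; it adds 1,2 to one of the two equivalent carbonyls of 24, and the tertiary alkoxide is O-alkylated in the flask by the very reactive chloride, the new quaternary centre being racemic and later destroyed.

Step 15
Reactants: 28 racemic 2,3-bis(benzyloxy)-4-(methoxymethoxy)-4-[(Z)-2-(A–B aryloxy)ethenyl]cyclobut-2-en-1-one
Product: 31 2,3-bis(benzyloxy)-6-(A–B aryloxy)-4-(methoxymethoxy)phenol (A–B–C trimer phenol with the ring C C6 hydroxyl free), via dienylketene 29 (not isolated), via cyclohexadienone 30 (not isolated)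
Conditions: PhMe (0.02 M, degassed), 110 °C, Ar
Reagents that add atoms: none
Why: This is the Moore rearrangement of a squarate-derived 4-alkenyl-4-alkoxycyclobutenone, a known thermal cascade. Heating opens the strained ring of 28 by conrotatory 4π electrocyclic cleavage of the bond between the carbonyl carbon and the quaternary carbon, giving dienylketene 29. The methoxymethoxy oxygen, the best donor on the sp3 carbon, rotates outward, which places the aryloxyvinyl group inward and cis to the ketene. The ketene carbon then bonds to the vinyl terminus in a thermal disrotatory 6π electrocyclisation, which closes ring C as a six-membered carbocycle, forms the C6–C1 bond and gives dienone 30. Enolisation of 30 is driven by aromatisation and gives phenol 31. No stereocentre survives, because the quaternary carbon of 28 and the sp3 carbon of 30 both become sp2, so the racemic nature of 28 does not matter. Regiochemistry is fixed by connectivity alone: the squarate carbons become C3 to C6 with their oxygens, the vinyl carbons become C2 (the single hydrogen) and C1 (the ring B ether), and only the former ketene oxygen on C6 is left free. The one selectivity needed is the outward torquoselectivity, which the oxygen donor secures; the Z aryloxy group lies inside the closing triene but the attacking ketene carbon is sp-hybridised and unencumbered, and high dilution in degassed toluene should suppress ketene dimerisation.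

Step 16
Reactants: 31 A–B–C trimer phenol; 9 (3,5-bis(benzyloxy)-4-{[(Z)-2-bromoethenyl]oxy}phenyl)boronic acid
Product: 32 A–B–C–D tetramer (Z)-bromovinyl ether (the ring C C6 oxygen of 31 bound to C1 of a 3,5-bis(benzyloxy)-4-{[(Z)-2-bromoethenyl]oxy}phenyl ring D)
Conditions: Cu(OAc)2 (1 equiv), pyridine, 4 Å MS, CH2Cl2, dry air, rt; 9 (2 equiv)
Reagents that add atoms: none
Why: Chan–Lam coupling as in step 13; the only free hydroxyl of 31 is arylated, its ortho and para positions carry oxygen substituents so oxidative C–C coupling is blocked, and the MOM acetal is stable to pyridine and Cu(OAc)2.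

Step 17
Reactants: 32 A–B–C–D tetramer (Z)-bromovinyl ether; 24 dibenzyl squarate
Product: 35 racemic 2,3-bis(benzyloxy)-4-(methoxymethoxy)-4-[(Z)-2-(A–D aryloxy)ethenyl]cyclobut-2-en-1-one, via vinyllithium 33 (not isolated), via lithium alkoxide 34 (not isolated)
Conditions: t-BuLi (2.0 equiv, added to 32), THF, −78 °C; 24, −78 °C; MOMCl, −78 to 0 °C
Reagents that add atoms: chloromethyl methyl ether, COCCl
Why: Same exchange, 1,2-addition and capping as step 14; exchange at the vinyl bromide is far faster than directed metalation next to the ring C acetal, and exact stoichiometry leaves no excess base.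

Step 18
Reactants: 35 racemic 2,3-bis(benzyloxy)-4-(methoxymethoxy)-4-[(Z)-2-(A–D aryloxy)ethenyl]cyclobut-2-en-1-one
Product: 38 A–E pentamer phenol (ring E with C6 hydroxyl free, C5 and C4 benzyloxy, C3 methoxymethoxy, C1 bound to the ring D oxygen), via dienylketene 36 (not isolated), via cyclohexadienone 37 (not isolated)
Conditions: PhMe (0.02 M, degassed), 110 °C, Ar
Reagents that add atoms: none
Why: Second Moore rearrangement by the same 4π opening, 6π closure and enolisation as in step 15; it builds ring E with its single hydrogen on C2 and only the C6 hydroxyl free.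

Step 19
Reactants: 38 A–E pentamer phenol; 18 {3,5-bis(benzyloxy)-4-[3,4,5-tris(benzyloxy)phenoxy]phenyl}boronic acid
Product: 39 hexadecabenzyl bis(methoxymethyl) ether of the target (MOM on ring C C3 and ring E C3)
Conditions: Cu(OAc)2 (1 equiv), pyridine, 4 Å MS, CH2Cl2, dry air, rt; 18 (2 equiv)
Reagents that add atoms: none
Why: Chan–Lam coupling as in step 16; it joins the ring E C6 oxygen to the unhindered ring F C1 and brings in rings F and G together.

Step 20
Reactants: 39 hexadecabenzyl bis(methoxymethyl) ether of the target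
Product: 40 hexadecabenzyl ether of the target with free hydroxyls on ring C C3 and ring E C3
Conditions: ZnBr2, n-PrSH, CH2Cl2, 0 °C to rt
Reagents that add atoms: none
Why: Lewis-acid cleavage of aryl MOM ethers with a thiol, which traps the methoxymethyl cation before it can alkylate the electron-rich rings; benzyl and diaryl ethers are stable under these conditions.

Step 21
Reactants: 40 hexadecabenzyl ether of the target
Product: 41 the target heptamer (CNP0292517.0)
Conditions: H2 (1 atm), Pd/C, THF/MeOH (degassed), rt; filtration under Ar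
Reagents that add atoms: none
Why: Hydrogenolysis of aryl benzyl ethers under neutral conditions releases only toluene; diaryl ethers and the arene rings are not reduced at 1 atm, and no stereocentre is at stake.

## Compound list

1 | 4-bromo-2,6-difluorobenzaldehyde | O=Cc1c(F)cc(Br)cc1F | starting material
2 | benzyl alcohol | OCc1ccccc1 | starting material
3 | 2,6-bis(benzyloxy)-4-bromobenzaldehyde | O=Cc1c(OCc9ccccc9)cc(Br)cc1OCc9ccccc9 | intermediate
4 | 2,6-bis(benzyloxy)-4-bromophenyl formate (not isolated) | O=COc1c(OCc9ccccc9)cc(Br)cc1OCc9ccccc9 | intermediate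
5 | 2,6-bis(benzyloxy)-4-bromophenol | Oc1c(OCc9ccccc9)cc(Br)cc1OCc9ccccc9 | intermediate
6 | 2,6-bis(benzyloxy)-4-(4,4,5,5-tetramethyl-1,3,2-dioxaborolan-2-yl)phenol | Oc1c(OCc9ccccc9)cc(B2OC(C)(C)C(C)(C)O2)cc1OCc9ccccc9 | intermediate
7 | 1,2-dibromoethene (E/Z mixture) | BrC=CBr | starting material
8 | 2-(3,5-bis(benzyloxy)-4-{[(Z)-2-bromoethenyl]oxy}phenyl)-4,4,5,5-tetramethyl-1,3,2-dioxaborolane | Br/C=C\Oc1c(OCc9ccccc9)cc(B2OC(C)(C)C(C)(C)O2)cc1OCc9ccccc9 | intermediate
9 | (3,5-bis(benzyloxy)-4-{[(Z)-2-bromoethenyl]oxy}phenyl)boronic acid | Br/C=C\Oc1c(OCc9ccccc9)cc(B(O)O)cc1OCc9ccccc9 | intermediate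
10 | benzyl bromide | BrCc1ccccc1 | starting material
11 | 1,2,3-tris(benzyloxy)-5-bromobenzene | Brc1cc(OCc9ccccc9)c(OCc9ccccc9)c(OCc9ccccc9)c1 | intermediate
12 | [3,4,5-tris(benzyloxy)phenyl]lithium (not isolated) | [Li]c1cc(OCc9ccccc9)c(OCc9ccccc9)c(OCc9ccccc9)c1 | intermediate
13 | lithium triisopropoxy[3,4,5-tris(benzyloxy)phenyl]borate (not isolated) | [Li+].CC(C)O[B-](OC(C)C)(OC(C)C)c1cc(OCc9ccccc9)c(OCc9ccccc9)c(OCc9ccccc9)c1 | intermediate
14 | [3,4,5-tris(benzyloxy)phenyl]boronic acid | OB(O)c1cc(OCc9ccccc9)c(OCc9ccccc9)c(OCc9ccccc9)c1 | intermediate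
15 | 1,3-bis(benzyloxy)-5-bromo-2-[3,4,5-tris(benzyloxy)phenoxy]benzene (F–G bromide) | Brc1cc(OCc9ccccc9)c(Oc2cc(OCc9ccccc9)c(OCc9ccccc9)c(OCc9ccccc9)c2)c(OCc9ccccc9)c1 | intermediate
16 | {3,5-bis(benzyloxy)-4-[3,4,5-tris(benzyloxy)phenoxy]phenyl}lithium (not isolated) | [Li]c1cc(OCc9ccccc9)c(Oc2cc(OCc9ccccc9)c(OCc9ccccc9)c(OCc9ccccc9)c2)c(OCc9ccccc9)c1 | intermediate
17 | lithium triisopropoxy{3,5-bis(benzyloxy)-4-[3,4,5-tris(benzyloxy)phenoxy]phenyl}borate (not isolated) | [Li+].CC(C)O[B-](OC(C)C)(OC(C)C)c1cc(OCc9ccccc9)c(Oc2cc(OCc9ccccc9)c(OCc9ccccc9)c(OCc9ccccc9)c2)c(OCc9ccccc9)c1 | intermediate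
18 | {3,5-bis(benzyloxy)-4-[3,4,5-tris(benzyloxy)phenoxy]phenyl}boronic acid (F–G boronic acid) | OB(O)c1cc(OCc9ccccc9)c(Oc2cc(OCc9ccccc9)c(OCc9ccccc9)c(OCc9ccccc9)c2)c(OCc9ccccc9)c1 | intermediate
19 | 2,4,6-trihydroxybenzaldehyde | O=Cc1c(O)cc(O)cc1O | starting material
20 | 2,4,6-tris(benzyloxy)benzaldehyde | O=Cc1c(OCc9ccccc9)cc(OCc9ccccc9)cc1OCc9ccccc9 | intermediate
21 | 2,4,6-tris(benzyloxy)phenyl formate (not isolated) | O=COc1c(OCc9ccccc9)cc(OCc9ccccc9)cc1OCc9ccccc9 | intermediate
22 | 2,4,6-tris(benzyloxy)phenol | Oc1c(OCc9ccccc9)cc(OCc9ccccc9)cc1OCc9ccccc9 | intermediate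
23 | squaric acid (3,4-dihydroxycyclobut-3-ene-1,2-dione) | OC1=C(O)C(=O)C1=O | starting material
24 | dibenzyl squarate (3,4-bis(benzyloxy)cyclobut-3-ene-1,2-dione) | O=C1C(=O)C(OCc9ccccc9)=C1OCc9ccccc9 | intermediate
25 | 1,3-bis(benzyloxy)-2-{[(Z)-2-bromoethenyl]oxy}-5-[2,4,6-tris(benzyloxy)phenoxy]benzene (A–B bromovinyl ether) | Br/C=C\Oc2c(OCc9ccccc9)cc(Oc3c(OCc9ccccc9)cc(OCc9ccccc9)cc3OCc9ccccc9)cc2OCc9ccccc9 | intermediate
26 | (Z)-2-(A–B aryloxy)ethenyllithium (not isolated) | [Li]/C=C\Oc2c(OCc9ccccc9)cc(Oc3c(OCc9ccccc9)cc(OCc9ccccc9)cc3OCc9ccccc9)cc2OCc9ccccc9 | intermediate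
27 | racemic lithium 2,3-bis(benzyloxy)-4-oxo-1-[(Z)-2-(A–B aryloxy)ethenyl]cyclobut-2-en-1-olate (not isolated) | [Li+].[O-]C1(/C=C\Oc2c(OCc9ccccc9)cc(Oc3c(OCc9ccccc9)cc(OCc9ccccc9)cc3OCc9ccccc9)cc2OCc9ccccc9)C(OCc9ccccc9)=C(OCc9ccccc9)C1=O | intermediate
28 | racemic 2,3-bis(benzyloxy)-4-(methoxymethoxy)-4-[(Z)-2-(A–B aryloxy)ethenyl]cyclobut-2-en-1-one | O=C1C(OCc9ccccc9)=C(OCc9ccccc9)C1(OCOC)/C=C\Oc2c(OCc9ccccc9)cc(Oc3c(OCc9ccccc9)cc(OCc9ccccc9)cc3OCc9ccccc9)cc2OCc9ccccc9 | intermediate
29 | (3Z,5Z)-6-(A–B aryloxy)-2,3-bis(benzyloxy)-4-(methoxymethoxy)hexa-1,3,5-trien-1-one, the dienylketene (not isolated) | O=C=C(OCc9ccccc9)/C(OCc9ccccc9)=C(OCOC)\C=C/Oc2c(OCc9ccccc9)cc(Oc3c(OCc9ccccc9)cc(OCc9ccccc9)cc3OCc9ccccc9)cc2OCc9ccccc9 | intermediate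
30 | racemic 6-(A–B aryloxy)-2,3-bis(benzyloxy)-4-(methoxymethoxy)cyclohexa-2,4-dien-1-one (not isolated) | O=C1C(OCc9ccccc9)=C(OCc9ccccc9)C(OCOC)=CC1Oc2c(OCc9ccccc9)cc(Oc3c(OCc9ccccc9)cc(OCc9ccccc9)cc3OCc9ccccc9)cc2OCc9ccccc9 | intermediate
31 | 2,3-bis(benzyloxy)-6-(A–B aryloxy)-4-(methoxymethoxy)phenol (A–B–C trimer phenol) | Oc1c(OCc9ccccc9)c(OCc9ccccc9)c(OCOC)cc1Oc2c(OCc9ccccc9)cc(Oc3c(OCc9ccccc9)cc(OCc9ccccc9)cc3OCc9ccccc9)cc2OCc9ccccc9 | intermediate
32 | A–B–C–D tetramer (Z)-bromovinyl ether | Br/C=C\Oc4c(OCc9ccccc9)cc(Oc1c(OCc9ccccc9)c(OCc9ccccc9)c(OCOC)cc1Oc2c(OCc9ccccc9)cc(Oc3c(OCc9ccccc9)cc(OCc9ccccc9)cc3OCc9ccccc9)cc2OCc9ccccc9)cc4OCc9ccccc9 | intermediate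
33 | (Z)-2-(A–D aryloxy)ethenyllithium (not isolated) | [Li]/C=C\Oc4c(OCc9ccccc9)cc(Oc1c(OCc9ccccc9)c(OCc9ccccc9)c(OCOC)cc1Oc2c(OCc9ccccc9)cc(Oc3c(OCc9ccccc9)cc(OCc9ccccc9)cc3OCc9ccccc9)cc2OCc9ccccc9)cc4OCc9ccccc9 | intermediate
34 | racemic lithium 2,3-bis(benzyloxy)-4-oxo-1-[(Z)-2-(A–D aryloxy)ethenyl]cyclobut-2-en-1-olate (not isolated) | [Li+].[O-]C5(/C=C\Oc4c(OCc9ccccc9)cc(Oc1c(OCc9ccccc9)c(OCc9ccccc9)c(OCOC)cc1Oc2c(OCc9ccccc9)cc(Oc3c(OCc9ccccc9)cc(OCc9ccccc9)cc3OCc9ccccc9)cc2OCc9ccccc9)cc4OCc9ccccc9)C(OCc9ccccc9)=C(OCc9ccccc9)C5=O | intermediate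
35 | racemic 2,3-bis(benzyloxy)-4-(methoxymethoxy)-4-[(Z)-2-(A–D aryloxy)ethenyl]cyclobut-2-en-1-one | O=C5C(OCc9ccccc9)=C(OCc9ccccc9)C5(OCOC)/C=C\Oc4c(OCc9ccccc9)cc(Oc1c(OCc9ccccc9)c(OCc9ccccc9)c(OCOC)cc1Oc2c(OCc9ccccc9)cc(Oc3c(OCc9ccccc9)cc(OCc9ccccc9)cc3OCc9ccccc9)cc2OCc9ccccc9)cc4OCc9ccccc9 | intermediate
36 | (3Z,5Z)-6-(A–D aryloxy)-2,3-bis(benzyloxy)-4-(methoxymethoxy)hexa-1,3,5-trien-1-one, the dienylketene (not isolated) | O=C=C(OCc9ccccc9)/C(OCc9ccccc9)=C(OCOC)\C=C/Oc4c(OCc9ccccc9)cc(Oc1c(OCc9ccccc9)c(OCc9ccccc9)c(OCOC)cc1Oc2c(OCc9ccccc9)cc(Oc3c(OCc9ccccc9)cc(OCc9ccccc9)cc3OCc9ccccc9)cc2OCc9ccccc9)cc4OCc9ccccc9 | intermediate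
37 | racemic 6-(A–D aryloxy)-2,3-bis(benzyloxy)-4-(methoxymethoxy)cyclohexa-2,4-dien-1-one (not isolated) | O=C5C(OCc9ccccc9)=C(OCc9ccccc9)C(OCOC)=CC5Oc4c(OCc9ccccc9)cc(Oc1c(OCc9ccccc9)c(OCc9ccccc9)c(OCOC)cc1Oc2c(OCc9ccccc9)cc(Oc3c(OCc9ccccc9)cc(OCc9ccccc9)cc3OCc9ccccc9)cc2OCc9ccccc9)cc4OCc9ccccc9 | intermediate
38 | A–E pentamer phenol: 2,3-bis(benzyloxy)-6-(A–D aryloxy)-4-(methoxymethoxy)phenol | Oc5c(OCc9ccccc9)c(OCc9ccccc9)c(OCOC)cc5Oc4c(OCc9ccccc9)cc(Oc1c(OCc9ccccc9)c(OCc9ccccc9)c(OCOC)cc1Oc2c(OCc9ccccc9)cc(Oc3c(OCc9ccccc9)cc(OCc9ccccc9)cc3OCc9ccccc9)cc2OCc9ccccc9)cc4OCc9ccccc9 | intermediate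
39 | hexadecabenzyl bis(methoxymethyl) ether of the target (MOM on ring C C3 and ring E C3) | C(c9ccccc9)Oc7cc(Oc6c(OCc9ccccc9)cc(Oc5c(OCc9ccccc9)c(OCc9ccccc9)c(OCOC)cc5Oc4c(OCc9ccccc9)cc(Oc1c(OCc9ccccc9)c(OCc9ccccc9)c(OCOC)cc1Oc2c(OCc9ccccc9)cc(Oc3c(OCc9ccccc9)cc(OCc9ccccc9)cc3OCc9ccccc9)cc2OCc9ccccc9)cc4OCc9ccccc9)cc6OCc9ccccc9)cc(OCc9ccccc9)c7OCc9ccccc9 | intermediate
40 | hexadecabenzyl ether of the target (free hydroxyls on ring C C3 and ring E C3) | C(c9ccccc9)Oc7cc(Oc6c(OCc9ccccc9)cc(Oc5c(OCc9ccccc9)c(OCc9ccccc9)c(O)cc5Oc4c(OCc9ccccc9)cc(Oc1c(OCc9ccccc9)c(OCc9ccccc9)c(O)cc1Oc2c(OCc9ccccc9)cc(Oc3c(OCc9ccccc9)cc(OCc9ccccc9)cc3OCc9ccccc9)cc2OCc9ccccc9)cc4OCc9ccccc9)cc6OCc9ccccc9)cc(OCc9ccccc9)c7OCc9ccccc9 | intermediate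
41 | target heptamer CNP0292517.0 (no stereocentre) | Oc1cc(O)c(Oc2cc(O)c(Oc3cc(O)c(O)c(O)c3Oc3cc(O)c(Oc4cc(O)c(O)c(O)c4Oc4cc(O)c(Oc5cc(O)c(O)c(O)c5)c(O)c4)c(O)c3)c(O)c2)c(O)c1 | target

## Step count and least certain steps

Total: 21 steps. Longest linear sequence: 14 steps (steps 1, 2, 3, 4, 5, 13, 14, 15, 16, 17, 18, 19, 20, 21).

Step 15 (key step; the same applies to step 18).
- Most likely to go wrong: diversion of the dienylketene before ring closure. The bulky aryloxy group on the inside of the vinyl terminus may slow the 6π closure enough for ketene dimerisation or capture by adventitious water to compete, and the acetal may be partly lost on heating.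
- Fallback, from 27 back to 31: the lithium alkoxide 27 would be quenched with aqueous NH4Cl instead of MOMCl to give the racemic 4-hydroxycyclobutenone F1. A free hydroxyl is the strongest outward-directing donor and such compounds rearrange at lower temperature, so heating F1 in toluene should give the hydroquinone F2. The two hydroxyls would then be differentiated after the ring expansion by selective etherification (MOMCl, 1 equiv, i-Pr2NEt, CH2Cl2, 0 °C) of the less hindered one next to the ring hydrogen, which returns to 31.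

Step 16 (the same applies to steps 13 and 19).
- Most likely to go wrong: slow C–O bond formation at a phenol with two ortho substituents, so that oxidation of the electron-rich phenol by divalent copper and air, or protodeboronation and homocoupling of 9, overtake the coupling.
- Fallback, from 31 back to 32: a non-oxidative, ligand-accelerated Ullmann coupling with an aryl bromide. Phenol 5 would be allylated (allyl bromide, K2CO3, DMF) to 2-(allyloxy)-1,3-bis(benzyloxy)-5-bromobenzene F3. Coupling of 31 with F3 (CuI, picolinic acid, K3PO4, DMSO, 90 °C) would give the tetramer allyl ether F4. Deallylation with Pd(PPh3)4 (zerovalent palladium) and morpholine would give the tetramer phenol F5. Addition of F5 to bromoethyne (7, Cs2CO3, DMF, as in step 4) would then give 32.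

Step 14 (the same applies to step 17).
- Most likely to go wrong: decay of the vinyllithium before it meets 24, by loss of aryloxide or by proton transfer from a benzylic or ring position, and incomplete capping of the hindered tertiary alkoxide.
- Fallback, from 25 back to 28: 25 would be treated with LiN(i-Pr)2 (2.2 equiv, THF, −78 °C) to eliminate HBr and form the lithium aryloxyacetylide F6, which has no β-leaving-group problem. Addition to 24 and capping with MOMCl would give the racemic 4-alkynylcyclobutenone F7. Semi-hydrogenation (H2, Pd/CaCO3 poisoned with Pb(OAc)2, quinoline, EtOAc) would deliver the Z alkene 28.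

Step 4.
- Most likely to go wrong: loss of the boron group from the electron-rich phenoxide under hot carbonate, or inefficient capture of bromoethyne.
- Fallback, from 6 back to 25: vinylation would be postponed until no boron is present. Phenol 6 would be allylated (allyl bromide, K2CO3, DMF) to the allyl ether F8 and the pinacol ester cleaved (NaIO4, NH4OAc) to the boronic acid F9. Chan–Lam coupling of F9 with 22 would give the A–B allyl ether F10, and deallylation (Pd(PPh3)4, zerovalent palladium, morpholine) the A–B phenol F11. Addition of F11 to bromoethyne (7, Cs2CO3, DMF) would give 25. Ring D would then be introduced in the same way through F4 and F5.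

Step 21.
- Most likely to go wrong: stalling of the hydrogenolysis when partly debenzylated material precipitates or poisons the catalyst, and oxidation of the free polyphenol during filtration.
- Fallback, from 40 back to 41: Lewis-acid debenzylation with BCl3 and pentamethylbenzene as cation scavenger in CH2Cl2 at −78 °C, followed by methanol quench; no new compound is made on the way.

## Further compounds

F1 | step 15 | racemic 2,3-bis(benzyloxy)-4-hydroxy-4-[(Z)-2-(A–B aryloxy)ethenyl]cyclobut-2-en-1-one | O=C1C(OCc9ccccc9)=C(OCc9ccccc9)C1(O)/C=C\Oc2c(OCc9ccccc9)cc(Oc3c(OCc9ccccc9)cc(OCc9ccccc9)cc3OCc9ccccc9)cc2OCc9ccccc9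
F2 | step 15 | 2,3-bis(benzyloxy)-5-(A–B aryloxy)benzene-1,4-diol | Oc1c(OCc9ccccc9)c(OCc9ccccc9)c(O)cc1Oc2c(OCc9ccccc9)cc(Oc3c(OCc9ccccc9)cc(OCc9ccccc9)cc3OCc9ccccc9)cc2OCc9ccccc9
F3 | step 16 | 2-(allyloxy)-1,3-bis(benzyloxy)-5-bromobenzene | C=CCOc1c(OCc9ccccc9)cc(Br)cc1OCc9ccccc9
F4 | step 16 | A–B–C–D tetramer allyl ether (allyl on the ring D C4 oxygen) | C=CCOc4c(OCc9ccccc9)cc(Oc1c(OCc9ccccc9)c(OCc9ccccc9)c(OCOC)cc1Oc2c(OCc9ccccc9)cc(Oc3c(OCc9ccccc9)cc(OCc9ccccc9)cc3OCc9ccccc9)cc2OCc9ccccc9)cc4OCc9ccccc9
F5 | step 16 | A–B–C–D tetramer phenol (free hydroxyl on ring D C4) | Oc4c(OCc9ccccc9)cc(Oc1c(OCc9ccccc9)c(OCc9ccccc9)c(OCOC)cc1Oc2c(OCc9ccccc9)cc(Oc3c(OCc9ccccc9)cc(OCc9ccccc9)cc3OCc9ccccc9)cc2OCc9ccccc9)cc4OCc9ccccc9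
F6 | step 14 | lithium (A–B aryloxy)acetylide | [Li]C#COc2c(OCc9ccccc9)cc(Oc3c(OCc9ccccc9)cc(OCc9ccccc9)cc3OCc9ccccc9)cc2OCc9ccccc9
F7 | step 14 | racemic 2,3-bis(benzyloxy)-4-(methoxymethoxy)-4-[(A–B aryloxy)ethynyl]cyclobut-2-en-1-one | O=C1C(OCc9ccccc9)=C(OCc9ccccc9)C1(OCOC)C#COc2c(OCc9ccccc9)cc(Oc3c(OCc9ccccc9)cc(OCc9ccccc9)cc3OCc9ccccc9)cc2OCc9ccccc9
F8 | step 4 | 2-[4-(allyloxy)-3,5-bis(benzyloxy)phenyl]-4,4,5,5-tetramethyl-1,3,2-dioxaborolane | C=CCOc1c(OCc9ccccc9)cc(B2OC(C)(C)C(C)(C)O2)cc1OCc9ccccc9
F9 | step 4 | [4-(allyloxy)-3,5-bis(benzyloxy)phenyl]boronic acid | C=CCOc1c(OCc9ccccc9)cc(B(O)O)cc1OCc9ccccc9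
F10 | step 4 | 2-(allyloxy)-1,3-bis(benzyloxy)-5-[2,4,6-tris(benzyloxy)phenoxy]benzene | C=CCOc2c(OCc9ccccc9)cc(Oc3c(OCc9ccccc9)cc(OCc9ccccc9)cc3OCc9ccccc9)cc2OCc9ccccc9
F11 | step 4 | 2,6-bis(benzyloxy)-4-[2,4,6-tris(benzyloxy)phenoxy]phenol | Oc2c(OCc9ccccc9)cc(Oc3c(OCc9ccccc9)cc(OCc9ccccc9)cc3OCc9ccccc9)cc2OCc9ccccc9
F0 | step 21 | none | none
A1 | alternative 1 | permethylated tris-ester (aryl esters B–O–CO–C, D–O–CO–E and F–O–CO–G) | COc1cc(OC)c(Oc2cc(OC)c(OC(=O)c3cc(OC)c(OC)c(OC)c3Oc3cc(OC)c(OC(=O)c4cc(OC)c(OC)c(OC)c4Oc4cc(OC)c(OC(=O)c5cc(OC)c(OC)c(OC)c5)c(OC)c4)c(OC)c3)c(OC)c2)c(OC)c1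
A2 | alternative 1 | octadecamethyl ether of the target | COc1cc(OC)c(Oc2cc(OC)c(Oc3cc(OC)c(OC)c(OC)c3Oc3cc(OC)c(Oc4cc(OC)c(OC)c(OC)c4Oc4cc(OC)c(Oc5cc(OC)c(OC)c(OC)c5)c(OC)c4)c(OC)c3)c(OC)c2)c(OC)c1
A3 | alternative 2 | [CpRu(η6-2,5-dichloro-1,3-bis(benzyloxy)benzene)]PF6, written as its components | Clc1cc(OCc9ccccc9)c(Cl)c(OCc9ccccc9)c1.[Ru+2].[cH-]1cccc1.F[P-](F)(F)(F)(F)F
A4 | alternative 2 | perbenzylated A–E pentamer phenol (free hydroxyl on ring E C6) | C(c9ccccc9)Oc1cc(OCc9ccccc9)c(Oc2cc(OCc9ccccc9)c(Oc3cc(OCc9ccccc9)c(OCc9ccccc9)c(OCc9ccccc9)c3Oc3cc(OCc9ccccc9)c(Oc4cc(OCc9ccccc9)c(OCc9ccccc9)c(OCc9ccccc9)c4O)c(OCc9ccccc9)c3)c(OCc9ccccc9)c2)c(OCc9ccccc9)c1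
A5 | alternative 2 | 3,4,5-tris(benzyloxy)phenol | Oc1cc(OCc9ccccc9)c(OCc9ccccc9)c(OCc9ccccc9)c1
A6 | alternative 2 | cyclopentadienylruthenium hexafluorophosphate complex (on ring F) of the octadecabenzyl ether of the target, written as its components | C(c9ccccc9)Oc1cc(OCc9ccccc9)c(Oc2cc(OCc9ccccc9)c(Oc3cc(OCc9ccccc9)c(OCc9ccccc9)c(OCc9ccccc9)c3Oc3cc(OCc9ccccc9)c(Oc4cc(OCc9ccccc9)c(OCc9ccccc9)c(OCc9ccccc9)c4Oc4cc(OCc9ccccc9)c(Oc5cc(OCc9ccccc9)c(OCc9ccccc9)c(OCc9ccccc9)c5)c(OCc9ccccc9)c4)c(OCc9ccccc9)c3)c(OCc9ccccc9)c2)c(OCc9ccccc9)c1.[Ru+2].[cH-]1cccc1.F[P-](F)(F)(F)(F)F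
A7 | alternative 3 | methyl 6-aryloxy-3,5-dioxohexanoate of the benzylated B–G hexamer (chain on the ring B C1 oxygen) | COC(=O)CC(=O)CC(=O)COc2cc(OCc9ccccc9)c(Oc3cc(OCc9ccccc9)c(OCc9ccccc9)c(OCc9ccccc9)c3Oc3cc(OCc9ccccc9)c(Oc4cc(OCc9ccccc9)c(OCc9ccccc9)c(OCc9ccccc9)c4Oc4cc(OCc9ccccc9)c(Oc5cc(OCc9ccccc9)c(OCc9ccccc9)c(OCc9ccccc9)c5)c(OCc9ccccc9)c4)c(OCc9ccccc9)c3)c(OCc9ccccc9)c2
A8 | alternative 3 | heptamer with free phloroglucinol ring A and fifteen benzyl ethers | Oc1cc(O)c(Oc2cc(OCc9ccccc9)c(Oc3cc(OCc9ccccc9)c(OCc9ccccc9)c(OCc9ccccc9)c3Oc3cc(OCc9ccccc9)c(Oc4cc(OCc9ccccc9)c(OCc9ccccc9)c(OCc9ccccc9)c4Oc4cc(OCc9ccccc9)c(Oc5cc(OCc9ccccc9)c(OCc9ccccc9)c(OCc9ccccc9)c5)c(OCc9ccccc9)c4)c(OCc9ccccc9)c3)c(OCc9ccccc9)c2)c(O)c1
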